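**Retrosynthetic overview**

- The target follows from its tribenzyl-protected form by one hydrogenolysis; ring B, with its pentyl chain and oxygen pattern, is carried intact from olivetol.
- The strategy rests on ring A and its contiguous substitution: position 1 carries CO2H, flanked by position 2 (diaryl ether oxygen) and position 6 (pentanoyl), with OMe at position 4 and hydrogen at positions 3 and 5. Ring A is cut across the 2,3-bond and the 6,1-bond into a two-carbon alkyne (positions 2 and 1, already bearing the ring B aryloxy group and the benzyl ester) and a 2-pyrone diene (positions 3 to 6, already bearing OMe and pentanoyl).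
- Ring A is the only ring formed: a pyrone/alkyne Diels-Alder reaction followed by loss of CO2.
- The alkyne comes from olivetol by benzylation, Vilsmeier formylation, Baeyer-Villiger oxidation to the phenol, trichloroethylene addition-elimination, then n-BuLi and benzyl chloroformate.
- The pyrone comes from 4-methoxy-6-methyl-2-pyrone by SeO2 oxidation, butyl Grignard addition and oxidation.

Key step: step 9

Remark on the chemistry: the 2-acylbenzoic acid of the target can equilibrate with its hydroxyphthalide (lactol) tautomer; the open keto acid is taken as the target structure.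

**Route**

Step 1
Reactants: 1 4-methoxy-6-methyl-2H-pyran-2-one
Product: 2 4-methoxy-2-oxo-2H-pyran-6-carbaldehyde
Conditions: SeO2, 1,4-dioxane, 160 °C, sealed tube
Reagents that add atoms: selenium dioxide, O=[Se]=O
Why: Riley oxidation; the C6 methyl group is allylic and vinylogously activated by the lactone carbonyl, so SeO2 should take it to the aldehyde by the usual ene reaction and [2,3]-shift.

Step 2
Reactants: 2 4-methoxy-2-oxo-2H-pyran-6-carbaldehyde; 3 butylmagnesium bromide
Product: 4 6-(1-hydroxypentyl)-4-methoxy-2H-pyran-2-one (racemic)
Conditions: n-BuMgBr (1.05 equiv), THF, −78 °C; then 1 M HCl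
Reagents that add atoms: none
Why: Grignard 1,2-addition; at −78 °C the aldehyde is far more electrophilic than the vinylogous ester/lactone of the pyrone, and the new carbinol stereocentre forms racemic and is erased in step 3.

Step 3
Reactants: 4 6-(1-hydroxypentyl)-4-methoxy-2H-pyran-2-one
Product: 5 4-methoxy-6-pentanoyl-2H-pyran-2-one
Conditions: Dess-Martin periodinane, CH2Cl2, 0 °C to rt
Reagents that add atoms: none
Why: Dess-Martin oxidation of a secondary allylic-type alcohol under neutral conditions that should leave the pyrone untouched.

Step 4
Reactants: 6 olivetol (5-pentylbenzene-1,3-diol)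
Product: 7 1,3-bis(benzyloxy)-5-pentylbenzene
Conditions: BnBr (2.2 equiv), K2CO3, DMF, 60 °C
Reagents that add atoms: benzyl bromide, BrCc1ccccc1
Why: Williamson ether synthesis; both phenols should be O-benzylated with a weak base in a polar aprotic solvent.

Step 5
Reactants: 7 1,3-bis(benzyloxy)-5-pentylbenzene
Product: 9 2,4-bis(benzyloxy)-6-pentylbenzaldehyde, via aryl iminium chloride 8 (not isolated)
Conditions: POCl3, DMF, 0 °C then 70 °C; then ice-water
Reagents that add atoms: N,N-dimethylformamide, CN(C)C=O; water, O
Why: Vilsmeier-Haack formylation; attack para to one benzyloxy group, ortho to the other and next to the pentyl chain should be favoured over the more hindered position between the two benzyloxy groups, as with other 5-alkylresorcinol diethers, and the iminium is hydrolysed on work-up.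

Step 6
Reactants: 9 2,4-bis(benzyloxy)-6-pentylbenzaldehyde
Product: 11 2,4-bis(benzyloxy)-6-pentylphenol, via aryl formate 10 (not isolated)
Conditions: mCPBA, CH2Cl2, 0 °C to rt; then K2CO3 (cat.), MeOH, rt, under argon
Reagents that add atoms: meta-chloroperoxybenzoic acid, OOC(=O)c1cccc(Cl)c1
Why: Baeyer-Villiger (Dakin-type) oxidation; in the Criegee intermediate of an ortho,para-dialkoxybenzaldehyde the electron-rich aryl group migrates to give the formate, which methanol should transesterify to the free phenol.

Step 7
Reactants: 11 2,4-bis(benzyloxy)-6-pentylphenol; 12 trichloroethylene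
Product: 13 1,5-bis(benzyloxy)-2-[(E)-1,2-dichloroethenyloxy]-3-pentylbenzene
Conditions: trichloroethylene (1.5 equiv), K2CO3, DMF, 70 °C
Reagents that add atoms: none
Why: Base-mediated addition-elimination of a phenoxide on trichloroethylene (through dichloroacetylene and anti addition) is the standard route to aryl (E)-1,2-dichlorovinyl ethers and installs the future diaryl ether oxygen-carbon bond without any aryl-oxygen coupling.

Step 8
Reactants: 13 1,5-bis(benzyloxy)-2-[(E)-1,2-dichloroethenyloxy]-3-pentylbenzene; 14 benzyl chloroformate
Product: 17 benzyl 3-[2,4-bis(benzyloxy)-6-pentylphenoxy]prop-2-ynoate, via chloroethynyl aryl ether 15 (not isolated), via lithium aryloxyacetylide 16 (not isolated)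
Conditions: n-BuLi (2.2 equiv), THF, −78 to −40 °C; then cannulated into ClCO2Bn (1.5 equiv), THF, −78 °C; neutral work-up, chromatography on Et3N-deactivated silica
Reagents that add atoms: none
Why: Ynol ether synthesis from a 1,2-dichlorovinyl ether; the first equivalent of n-BuLi should dehydrochlorinate to the chloroalkyne, the second should effect lithium-chlorine exchange, and the lithium acetylide is C-acylated by the chloroformate, with inverse addition keeping the electrophile in excess.

Step 9
Reactants: 5 4-methoxy-6-pentanoyl-2H-pyran-2-one; 17 benzyl 3-[2,4-bis(benzyloxy)-6-pentylphenoxy]prop-2-ynoate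
Product: 19 benzyl 2-[2,4-bis(benzyloxy)-6-pentylphenoxy]-4-methoxy-6-pentanoylbenzoate, via bicyclic lactone adduct 18 (not isolated)
Conditions: 5 (1.5 equiv), o-dichlorobenzene, BHT (cat.), 160 °C, sealed tube, argon
Reagents that add atoms: none
Why: The pyrone diene (C3=C4–C5=C6) should add thermally across the alkyne in a concerted intermolecular (4+2) cycloaddition, joining pyrone C3 to the aryloxy-bearing alkyne carbon (the bond between positions 2 and 3 of ring A) and pyrone C6 to the ester-bearing alkyne carbon (the bond between positions 6 and 1 of ring A), and the 2-oxabicyclo[2.2.2]octadienone 18 then expels CO2 by a retro-(4+2) step to give the benzene ring directly. The closest known reaction type is the thermal Diels-Alder reaction of 4-alkoxy-2-pyrones with propiolates and acetylenedicarboxylates, which delivers benzoates after decarboxylation. Ring A is closed by cycloaddition of two components, not by cyclisation of a chain, and is aromatised by extrusion, so neither an oxidation nor loss of a leaving group is needed; the two bridgehead stereocentres of 18 are transient and no stereocentre remains. The selectivity needed is regiochemical: pyrone C3 (β-carbon of the enol ether) is the nucleophilic diene terminus and pairs with the aryloxy-bearing alkyne carbon, the Michael-acceptor β-carbon of the propiolate, while the acyl-bearing C6, the electrophilic δ-position of the lactone, pairs with the ester-bearing carbon, the nucleophilic β-carbon of the ynol ether, so both polarisations call for the same orientation. The aryloxy group has no aliphatic β-hydrogen, so retro-ene fragmentation of the ynol ether to a ketene is not open at this temperature, and because the oxygen sits on an sp carbon it cannot be expelled during aromatisation.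

Step 10
Reactants: 19 benzyl 2-[2,4-bis(benzyloxy)-6-pentylphenoxy]-4-methoxy-6-pentanoylbenzoate
Product: 20 2-(2,4-dihydroxy-6-pentylphenoxy)-4-methoxy-6-pentanoylbenzoic acid (CNP0189595.0)
Conditions: H2 (1 atm), 10% Pd/C, EtOAc, rt; stopped after uptake of 3 equiv H2
Reagents that add atoms: none
Why: Catalytic hydrogenolysis of two aryl benzyl ethers and a benzyl ester at atmospheric pressure in a neutral solvent should be much faster than reduction of the hindered aryl alkyl ketone, so stopping at three equivalents of H2 should free both phenols and the acid with the ketone intact.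

**Compound list**

1 | 4-methoxy-6-methyl-2H-pyran-2-one | Cc1cc(OC)cc(=O)o1 | starting material
2 | 4-methoxy-2-oxo-2H-pyran-6-carbaldehyde | O=Cc1cc(OC)cc(=O)o1 | intermediate
3 | butylmagnesium bromide | CCCC[Mg]Br | starting material
4 | 6-(1-hydroxypentyl)-4-methoxy-2H-pyran-2-one (racemic) | CCCCC(O)c1cc(OC)cc(=O)o1 | intermediate
5 | 4-methoxy-6-pentanoyl-2H-pyran-2-one | CCCCC(=O)c1cc(OC)cc(=O)o1 | intermediate
6 | olivetol (5-pentylbenzene-1,3-diol) | CCCCCc1cc(O)cc(O)c1 | starting material
7 | 1,3-bis(benzyloxy)-5-pentylbenzene | CCCCCc1cc(OCc2ccccc2)cc(OCc2ccccc2)c1 | intermediate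
8 | N-[2,4-bis(benzyloxy)-6-pentylbenzylidene]-N-methylmethanaminium chloride (not isolated) | C[N+](C)=Cc1c(CCCCC)cc(OCc2ccccc2)cc1OCc1ccccc1.[Cl-] | intermediate
9 | 2,4-bis(benzyloxy)-6-pentylbenzaldehyde | O=Cc1c(CCCCC)cc(OCc2ccccc2)cc1OCc1ccccc1 | intermediate
10 | 2,4-bis(benzyloxy)-6-pentylphenyl formate (not isolated) | O=COc1c(CCCCC)cc(OCc2ccccc2)cc1OCc1ccccc1 | intermediate
11 | 2,4-bis(benzyloxy)-6-pentylphenol | Oc1c(CCCCC)cc(OCc2ccccc2)cc1OCc1ccccc1 | intermediate
12 | trichloroethylene | ClC=C(Cl)Cl | starting material
13 | 1,5-bis(benzyloxy)-2-[(E)-1,2-dichloroethenyloxy]-3-pentylbenzene | Cl/C=C(Cl)\Oc1c(CCCCC)cc(OCc2ccccc2)cc1OCc1ccccc1 | intermediate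
14 | benzyl chloroformate | O=C(Cl)OCc1ccccc1 | starting material
15 | 1,5-bis(benzyloxy)-2-(chloroethynyloxy)-3-pentylbenzene (not isolated) | ClC#COc1c(CCCCC)cc(OCc2ccccc2)cc1OCc1ccccc1 | intermediate
16 | lithium [2,4-bis(benzyloxy)-6-pentylphenoxy]acetylide (not isolated) | [Li]C#COc1c(CCCCC)cc(OCc2ccccc2)cc1OCc1ccccc1 | intermediate
17 | benzyl 3-[2,4-bis(benzyloxy)-6-pentylphenoxy]prop-2-ynoate | O=C(OCc1ccccc1)C#COc1c(CCCCC)cc(OCc2ccccc2)cc1OCc1ccccc1 | intermediate
18 | benzyl 8-[2,4-bis(benzyloxy)-6-pentylphenoxy]-5-methoxy-3-oxo-1-pentanoyl-2-oxabicyclo[2.2.2]octa-5,7-diene-7-carboxylate (racemic, not isolated) | CCCCC(=O)C12OC(=O)C(C(OC)=C1)C(Oc1c(CCCCC)cc(OCc3ccccc3)cc1OCc1ccccc1)=C2C(=O)OCc1ccccc1 | intermediate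
19 | benzyl 2-[2,4-bis(benzyloxy)-6-pentylphenoxy]-4-methoxy-6-pentanoylbenzoate | CCCCCc1cc(OCc2ccccc2)cc(OCc2ccccc2)c1Oc1cc(OC)cc(C(=O)CCCC)c1C(=O)OCc1ccccc1 | intermediate
20 | 2-(2,4-dihydroxy-6-pentylphenoxy)-4-methoxy-6-pentanoylbenzoic acid | CCCCCc1cc(O)cc(O)c1Oc1cc(OC)cc(C(=O)CCCC)c1C(=O)O | target

**Step count**

Total step count: 10. Longest linear sequence: 7 steps (steps 4, 5, 6, 7, 8, 9, 10, from olivetol); the pyrone branch (steps 1 to 3) converges at step 9.

**Steps most likely to fail**

1. Step 9. The push-pull alkyne may cycloadd too slowly, so that polymerisation or thermal decomposition of the ynol ether ester outruns the (4+2) addition, or the orientation may be incomplete. The fallback attaches the ether oxygen after ring A is made and sets out from 5 and 11. Commercial benzyl propiolate would be brominated (NBS, AgNO3 cat., acetone, rt) to benzyl 3-bromoprop-2-ynoate F1, a smaller and more electron-poor dienophile. F1 and pyrone 5, heated in toluene at 140 °C in a sealed tube, should pass through the bicyclic bromo lactone adduct F2 and lose CO2 to give benzyl 2-bromo-4-methoxy-6-pentanoylbenzoate F3, the same polarity argument placing bromine at position 2 of ring A. Ullmann diaryl ether coupling of F3 with phenol 11 (CuI, picolinic acid, K3PO4, DMSO, 90 °C) would return to the route at 19.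

2. Step 8. The lithium acetylide may add to the newly formed ynoate (over-addition at the ester or conjugate addition), and the product may hydrate at the aryloxy-bearing carbon on work-up. The fallback sets out from 13: the acetylide generated with n-BuLi would be carboxylated with CO2 at −78 °C to lithium 3-[2,4-bis(benzyloxy)-6-pentylphenoxy]prop-2-ynoate F4, a carboxylate that cannot be attacked a second time. The crude salt would be O-alkylated with benzyl bromide in DMF at rt, returning to the route at 17.

3. Step 10. Over-reduction of the aryl ketone may occur: to the benzylic alcohol, which would close onto the acid as a phthalide, or on to the methylene. The fallback sets out from 19 and gives 20 directly by Lewis-acid debenzylation instead of hydrogenation: BCl3 with pentamethylbenzene as cation scavenger, CH2Cl2, −78 °C, then aqueous work-up. These conditions should cleave the two aryl benzyl ethers and the benzyl ester while leaving the ketone, the diaryl ether and the methyl ether at position 4 of ring A (not ortho to a carbonyl) untouched.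

**Further compounds**

F1 | step 9 | benzyl 3-bromoprop-2-ynoate | O=C(OCc1ccccc1)C#CBr
F2 | step 9 | benzyl 8-bromo-5-methoxy-3-oxo-1-pentanoyl-2-oxabicyclo[2.2.2]octa-5,7-diene-7-carboxylate (racemic, not isolated) | CCCCC(=O)C12OC(=O)C(C(OC)=C1)C(Br)=C2C(=O)OCc1ccccc1
F3 | step 9 | benzyl 2-bromo-4-methoxy-6-pentanoylbenzoate | CCCCC(=O)c1cc(OC)cc(Br)c1C(=O)OCc1ccccc1
F4 | step 8 | lithium 3-[2,4-bis(benzyloxy)-6-pentylphenoxy]prop-2-ynoate | [Li+].[O-]C(=O)C#COc1c(CCCCC)cc(OCc2ccccc2)cc1OCc1ccccc1
F0 | step 10 | none | none
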